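All runs stem from a simulated flask for an exercise, noise included.

Of the 3 questions about this flask, the two on the excess rest on one quantity.

| setting | Monday's | Thursday's | flask |
|---|---|---|---|
| left-handed substrate | 0.15 M | 0.15 M | 0.15 M |
| right-handed substrate | 0.15 M | 0.15 M | 0.15 M |
| reagent | 0.17 M | 0.66 M | 0.330 M |
| free catalyst | 15 mM | 15 mM | 15 mM |
| precatalyst | 1.8 mM | 1.8 mM | 1.8 mM |
| remark | run made earlier | run made earlier |  |
| time |  |  | 4.0 d |

| run | time / d | left-handed product / % | right-handed product / % |
|---|---|---|---|
| Monday's | 0.625 | 31 | 14 |
| Monday's | 1.25 | 34 | 17 |
| Monday's | 1.67 | 34 | 18 |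
| Monday's | 2.50 | 33 | 18 |
| Monday's | 3.00 | 36 | 16 |
| Monday's | 4.00 | 39 | 20 |
| Thursday's | 0.208 | 43 | 28 |
| Thursday's | 0.625 | 49 | 38 |
| Thursday's | 1.04 | 48 | 46 |
| Thursday's | 1.67 | 51 | 48 |
| Thursday's | 2.50 | 52 | 52 |
| Thursday's | 3.00 | 51 | 47 |
| Thursday's | 4.00 | 49 | 47 |

(readings scatter by 2 percentage points)

- free catalyst is single-handed; left-handed substrate and right-handed substrate are mirror images of each other, charged as a racemate, each of them at the stated concentration
- an excess is the difference of the two amounts in percent of their sum
- an excess is below zero if the other one leads

* left-handed product and right-handed product together, in percent of the left-handed substrate and right-handed substrate charged together, at 4.0 d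
* excess of left-handed product over right-handed product in the product at 4.0 d
* whether the exchange between left-handed substrate and right-handed substrate keeps pace with the reaction: how far the product's excess at 4.0 d gets from its value without exchange to its value with instant exchange (above 80% keeps pace, below 20% hardly takes part, else lags behind)

1. The selectivity factor is the natural logarithm of the fraction of left-handed substrate left, divided by the same logarithm for right-handed substrate, in a run without exchange. Averaged over the earliest readings of Monday's and Thursday's runs, it reads 2.67, with the scatter of those readings.

2. I turn the question round. For exchange to keep pace, the substrate would have to stay racemic, and the product's excess would have to stay near (factor − 1)/(factor + 1), which is 45.5%. Yet Thursday's run reads 52% against 52% at 2.50 d, an excess of zero within scatter, which is the no-exchange value at full conversion. So I commit to "hardly takes part".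

3. Monday's total reaches 59.0%, close to the 56.7% its reagent covers, so I count reagent one to one. This flask's reagent covers 110%, so reagent is not the limiting reagent here.

4. My rule, for a flask without exchange: if a fraction g of right-handed substrate is left, then g raised to the factor is the left-handed fraction, and the product's excess is (g − g^factor)/(2 − g − g^factor).

The forecast gives 93%, an excess of 7%, and hardly takes part, with “About 10–15% of the right-handed substrate remains”.

The flask gives 90.7%, an excess of 12.7%, and hardly takes part, at 9.1% of the way.

    reagent + free catalyst + left-handed substrate → free catalyst + left-handed product (k = 0.0180 M⁻² s⁻¹)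
    reagent + free catalyst + right-handed substrate → free catalyst + right-handed product (k = 0.00690 M⁻² s⁻¹)
    left-handed substrate + racemization catalyst ⇌ right-handed substrate + racemization catalyst, rate k3*[racemization catalyst]*[left-handed substrate] forward; the back reaction follows from the equilibrium constant (k = 9.40 × 10⁻⁴ M⁻¹ s⁻¹)
    2 racemization catalyst → spent catalyst (k = 0.00590 M⁻¹ s⁻¹)
    free catalyst ⇌ dormant form (K = 1.80, k = 1.40 × 10⁻⁵ s⁻¹)
    precatalyst ⇌ racemization catalyst (K = 17.0, k = 5.60 × 10⁻⁵ s⁻¹)

At 4.00 d the flask keeps 16% of its right-handed substrate. With that g, the no-exchange rule gives an excess of 8.52%, less than the flask's excess.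

The neighbour flask with 0.083 M of reagent has reagent as its limiting reagent, covering 27.7% of its two substrates. Counting that reagent as used up and without exchange, the rule puts g at 83.3% and the excess at 39.7%. That neighbour flask gives 27.6% with an excess of 39.1%, and 0.20% of its reagent is left.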